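Ring C is disconnected at C2–C3 and C4–C4a. The key step exploits two features: C2 sits between O1 and ring B at the aldehyde oxidation level, and C4a is the only free, strongly nucleophilic carbon ortho to O1 on phloroglucinol-type ring A (C8 carries the geranyl group). An O-aryl oxocarbenium ion (C4a=C8a–O1=C2), released from a pivaloyloxy acetal of the fully geranylated phenol, takes up ethoxyethyne as the C3–C4 unit under control of a chiral counter-anion: C3 bonds to C2, setting 2S, and the ketenium carbon C4 is captured by C4a. Enol ether hydrolysis and desilylation complete the target.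

Key step: step 6

Assumption: both enantiomers of the chiral acid (step 6) and of the ligand in its fallback are available, and the one that delivers 2S is identified in a first test reaction.

Step 1
Reactants: 1 phloroglucinol; 2 geranyl bromide
Product: 3 2-geranylphloroglucinol
Conditions: 1 (3 equiv), DBU (1.1 equiv), THF, 0 °C to rt
Reagents that add atoms: none
Why: C-allylation of the ambident phloroglucinol anion at the primary allylic bromide should give the mono-C-geranyl triol with the E-olefin intact; all ring carbons are equivalent and excess 1 limits polyalkylation.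

Step 2
Reactants: 3 2-geranylphloroglucinol
Product: 4 2-geranyl-5-(triisopropylsilyloxy)benzene-1,3-diol
Conditions: TIPSCl (1.0 equiv), imidazole (2.2 equiv), DMF, −20 to 0 °C
Reagents that add atoms: chlorotriisopropylsilane, CC(C)[Si](Cl)(C(C)C)C(C)C
Why: Site-selective O-silylation; the hydroxyl para to the geranyl group is the only one without an ortho substituent, so the bulky silyl chloride should prefer it, leaving a symmetric diol.

Step 3
Reactants: 4 2-geranyl-5-(triisopropylsilyloxy)benzene-1,3-diol; 5 geraniol
Product: 6 2-geranyl-3-(geranyloxy)-5-(triisopropylsilyloxy)phenol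
Conditions: 5 (1.0 equiv), PPh3, DIAD, THF, 0 °C
Reagents that add atoms: none
Why: Mitsunobu etherification at the primary allylic carbon under neutral conditions; the two hydroxyls are equivalent, so one equivalent of geraniol should give mainly the mono-ether, with diether and recovered diol separated and the diol recycled.

Step 4
Reactants: 7 4-(tert-butyldimethylsilyloxy)benzaldehyde
Product: 8 chloro[4-(tert-butyldimethylsilyloxy)phenyl]methyl pivalate (racemic)
Conditions: pivaloyl chloride (1.0 equiv), ZnCl2 (2 mol%), CH2Cl2, 0 °C to rt; used crude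
Reagents that add atoms: pivaloyl chloride, CC(C)(C)C(Cl)=O
Why: Lewis-acid-catalysed addition of an acyl chloride across the aldehyde C=O gives the α-chloroalkyl ester, the same reaction type that gives chloromethyl pivalate; the new centre is racemic and is erased in step 6.

Step 5
Reactants: 6 2-geranyl-3-(geranyloxy)-5-(triisopropylsilyloxy)phenol; 8 chloro[4-(tert-butyldimethylsilyloxy)phenyl]methyl pivalate
Product: 9 [4-(tert-butyldimethylsilyloxy)phenyl][2-geranyl-3-(geranyloxy)-5-(triisopropylsilyloxy)phenoxy]methyl pivalate (racemic)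
Conditions: NaH (1.05 equiv), THF, 0 °C; then 8 (1.3 equiv), 0 °C to rt; Et3N-deactivated silica
Reagents that add atoms: none
Why: Phenoxide O-alkylation by an α-chloroalkyl pivalate, as in the formation of pivaloyloxymethyl aryl ethers, makes the O1–C2 bond; the hindered pivalate should suppress acyl transfer to the phenoxide.

Step 6
Reactants: 9 [4-(tert-butyldimethylsilyloxy)phenyl][2-geranyl-3-(geranyloxy)-5-(triisopropylsilyloxy)phenoxy]methyl pivalate; 10 ethoxyethyne
Product: 12 (2S)-2-[4-(tert-butyldimethylsilyloxy)phenyl]-8-geranyl-7-geranyloxy-5-(triisopropylsilyloxy)chroman-4-one, via 4-ethoxy-2H-chromene 11 (not isolated)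
Conditions: chiral imidodiphosphorimidate acid (IDPi, BINOL-derived, N-triflyl core, 5 mol%), 10 (5 equiv), toluene, 4 Å MS, −60 to −30 °C, dark; then 0.5 M aq. HCl, THF, 0 °C
Reagents that add atoms: water, O
Why: Proposed new method: the acid ionises the pivalate of 9 to a contact ion pair of the O-aryl oxocarbenium ion (C4a=C8a–O1=C2, a cationic 2-oxadiene) and the confined chiral anion; ethoxyethyne adds with its terminal carbon to C2 (C2–C3), the ethoxyketenium carbon so formed is captured at once by C4a (C4–C4a), loss of the C4a proton returns the acid, and dilute aqueous acid then hydrolyses enol ether 11 to ketone 12. Closest known reaction types are the Lewis-acid oxa-Povarov reaction of O-aryl oxocarbenium ions with alkenes, the acid-promoted ketenium–arene carbocyclisation of ynol ethers and IDPi-controlled additions to oxocarbenium ions released from acyloxy acetals; their combination in an enantioselective [4+2] with an ynol ether has not been shown. Ring C closes by a six-membered Friedel–Crafts attack that is endo with respect to the C4a–C8a arene bond and places the new C3=C4 bond inside the ring. The C2 stereocentre is set in the C2–C3 bond formation by the chiral anion, which should shield one face of the E-configured oxocarbenium ion, the catalyst enantiomer being chosen for 2S. Regiochemistry needs no control, since C8 carries the geranyl group and C4a is the only free carbon ortho to O1, and the slim sp-hybridised ketenium carbon should tolerate the neighbouring 5-silyloxy group. The Prins-type attack of the C8 geranyl double bond on C2 is to be outrun by the large excess of the ynol ether (and should be reversible on this strongly stabilised cation), and the excess ynol ether also takes up pivalic acid so that no free acid reaches the geranyl groups.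

Step 7
Reactants: 12 (2S)-2-[4-(tert-butyldimethylsilyloxy)phenyl]-8-geranyl-7-geranyloxy-5-(triisopropylsilyloxy)chroman-4-one
Product: 13 (2S)-8-geranyl-7-(geranyloxy)-5-hydroxy-2-(4-hydroxyphenyl)chroman-4-one (target)
Conditions: TBAF (2.5 equiv), AcOH (2.5 equiv), THF, 0 °C
Reagents that add atoms: none
Why: Fluoride cleaves both aryl silyl ethers; the acetic acid buffer keeps the phenols protonated, so the flavanone should not open to the chalcone and C2 should keep its configuration, while the allylic aryl ether is untouched.

Compound list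
1 | phloroglucinol (benzene-1,3,5-triol) | Oc1cc(O)cc(O)c1 | starting material
2 | geranyl bromide ((2E)-1-bromo-3,7-dimethylocta-2,6-diene) | CC(C)=CCC/C(C)=C/CBr | starting material
3 | 2-geranylphloroglucinol (2-[(2E)-3,7-dimethylocta-2,6-dien-1-yl]benzene-1,3,5-triol) | Oc1cc(O)c(C/C=C(\C)CCC=C(C)C)c(O)c1 | intermediate
4 | 2-geranyl-5-(triisopropylsilyloxy)benzene-1,3-diol | CC(C)[Si](Oc1cc(O)c(C/C=C(\C)CCC=C(C)C)c(O)c1)(C(C)C)C(C)C | intermediate
5 | geraniol ((2E)-3,7-dimethylocta-2,6-dien-1-ol) | CC(C)=CCC/C(C)=C/CO | starting material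
6 | 2-geranyl-3-(geranyloxy)-5-(triisopropylsilyloxy)phenol | CC(C)=CCC/C(C)=C/COc1cc(O[Si](C(C)C)(C(C)C)C(C)C)cc(O)c1C/C=C(\C)CCC=C(C)C | intermediate
7 | 4-(tert-butyldimethylsilyloxy)benzaldehyde | CC(C)(C)[Si](C)(C)Oc1ccc(C=O)cc1 | starting material
8 | chloro[4-(tert-butyldimethylsilyloxy)phenyl]methyl pivalate (racemic) | CC(C)(C)C(=O)OC(Cl)c1ccc(O[Si](C)(C)C(C)(C)C)cc1 | intermediate
9 | [4-(tert-butyldimethylsilyloxy)phenyl][2-geranyl-3-(geranyloxy)-5-(triisopropylsilyloxy)phenoxy]methyl pivalate (racemic at the acetal carbon) | CC(C)=CCC/C(C)=C/COc1cc(O[Si](C(C)C)(C(C)C)C(C)C)cc(OC(OC(=O)C(C)(C)C)c2ccc(O[Si](C)(C)C(C)(C)C)cc2)c1C/C=C(\C)CCC=C(C)C | intermediate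
10 | ethoxyethyne | C#COCC | starting material
11 | (2S)-2-[4-(tert-butyldimethylsilyloxy)phenyl]-4-ethoxy-8-geranyl-7-(geranyloxy)-5-(triisopropylsilyloxy)-2H-chromene | CC(C)=CCC/C(C)=C/COc1cc(O[Si](C(C)C)(C(C)C)C(C)C)c2c(c1C/C=C(\C)CCC=C(C)C)O[C@H](c1ccc(O[Si](C)(C)C(C)(C)C)cc1)C=C2OCC | intermediate (not isolated)
12 | (2S)-2-[4-(tert-butyldimethylsilyloxy)phenyl]-8-geranyl-7-(geranyloxy)-5-(triisopropylsilyloxy)chroman-4-one | CC(C)=CCC/C(C)=C/COc1cc(O[Si](C(C)C)(C(C)C)C(C)C)c2c(c1C/C=C(\C)CCC=C(C)C)O[C@H](c1ccc(O[Si](C)(C)C(C)(C)C)cc1)CC2=O | intermediate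
13 | (2S)-8-geranyl-7-(geranyloxy)-5-hydroxy-2-(4-hydroxyphenyl)chroman-4-one | CC(C)=CCC/C(C)=C/COc1cc(O)c2c(c1C/C=C(\C)CCC=C(C)C)O[C@H](c1ccc(O)cc1)CC2=O | target

Total step count: 7. Longest linear sequence: 6 steps (steps 1, 2, 3, 5, 6, 7 from phloroglucinol); step 4 is a one-step branch.

Steps most likely to fail

Step 6 (bears the label). The oxocarbenium ion may be captured by the C8 geranyl double bond in a Prins-type closure before the ynol ether arrives. The strong acid may also oligomerise the ynol ether or acetylate ring A, and the anion may give poor facial control. The fallback uses known chemistry and sets out from phenol 6. Magnesium-mediated ortho-formylation (MgCl2, Et3N, paraformaldehyde, MeCN, reflux) should give 3-geranyl-4-(geranyloxy)-2-hydroxy-6-(triisopropylsilyloxy)benzaldehyde F1, the only free ortho position being attacked. Addition of HC≡CMgBr (2.2 equiv, THF, 0 °C) gives the propargylic alcohol F2, and MnO2 (CH2Cl2, rt) oxidises it to the 2-hydroxyaryl ynone F3. Et2NH in EtOH closes F3 by oxa-Michael addition to 8-geranyl-7-(geranyloxy)-5-(triisopropylsilyloxy)chromone F4. Asymmetric conjugate addition of [4-(tert-butyldimethylsilyloxy)phenyl]boronic acid to F4 then follows, with Pd(OCOCF3)2, the t-BuPyOX enantiomer that delivers 2S, NH4PF6 and water in 1,2-dichloroethane at 60 °C. This returns to the route at 12.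

Step 4. The adduct of an acid chloride with this electron-rich aldehyde may revert to its components or ionise on handling, so that step 5 would pivaloylate the phenoxide instead of alkylating it. The fallback sets out from aldehyde 7. Thiophenol and pivaloyl chloride (pyridine, CH2Cl2, 0 °C) trap it as the O-pivaloyl hemithioacetal [4-(tert-butyldimethylsilyloxy)phenyl](phenylsulfanyl)methyl pivalate F5. SO2Cl2 (CH2Cl2, −78 to 0 °C) then exchanges the arylthio group for chloride irreversibly; no olefin is present at this stage. This returns to the route at 8.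

Step 2. Silylation may discriminate poorly between the unhindered hydroxyl and the two hydroxyls next to the geranyl group, giving regioisomers and bis-silyl ethers. The fallback inverts the order and sets out from 1. Monosilylation of excess phloroglucinol (TIPSCl, imidazole, DMF) gives 5-(triisopropylsilyloxy)benzene-1,3-diol F6. C-geranylation of F6 with 2 and DBU in THF should take place at the carbon between the two free hydroxyls, the other two activated carbons being flanked by the bulky silyl ether. This returns to the route at 4.

Further compounds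
F1 | step 6 | 3-geranyl-4-(geranyloxy)-2-hydroxy-6-(triisopropylsilyloxy)benzaldehyde | CC(C)=CCC/C(C)=C/COc1cc(O[Si](C(C)C)(C(C)C)C(C)C)c(C=O)c(O)c1C/C=C(\C)CCC=C(C)C
F2 | step 6 | 1-[3-geranyl-4-(geranyloxy)-2-hydroxy-6-(triisopropylsilyloxy)phenyl]prop-2-yn-1-ol (racemic) | CC(C)=CCC/C(C)=C/COc1cc(O[Si](C(C)C)(C(C)C)C(C)C)c(C(O)C#C)c(O)c1C/C=C(\C)CCC=C(C)C
F3 | step 6 | 1-[3-geranyl-4-(geranyloxy)-2-hydroxy-6-(triisopropylsilyloxy)phenyl]prop-2-yn-1-one | CC(C)=CCC/C(C)=C/COc1cc(O[Si](C(C)C)(C(C)C)C(C)C)c(C(=O)C#C)c(O)c1C/C=C(\C)CCC=C(C)C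
F4 | step 6 | 8-geranyl-7-(geranyloxy)-5-(triisopropylsilyloxy)-4H-chromen-4-one | CC(C)=CCC/C(C)=C/COc1cc(O[Si](C(C)C)(C(C)C)C(C)C)c2c(c1C/C=C(\C)CCC=C(C)C)OC=CC2=O
F5 | step 4 | [4-(tert-butyldimethylsilyloxy)phenyl](phenylsulfanyl)methyl pivalate (racemic) | CC(C)(C)C(=O)OC(Sc1ccccc1)c1ccc(O[Si](C)(C)C(C)(C)C)cc1
F6 | step 2 | 5-(triisopropylsilyloxy)benzene-1,3-diol | CC(C)[Si](Oc1cc(O)cc(O)c1)(C(C)C)C(C)C
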